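**Strategy.** The six-membered ring (C1, C14, C13, C12, C11, C10) is built on a sugar by a deacylative Michael/aldol [3+3] annulation. The step exploits the alternation in that ring of a ketone-level carbon (C14, later an epoxide carbon) flanked by C1 and C13 with an enal-level C10–C11–C12 unit: 3-methylpentane-2,4-dione adds through C1 to C10 of a 2-methylpropenal and, after loss of one acetyl group, condenses through C13 with the C12 aldehyde. The precursor is an L-arabinose-derived furanose that already holds C6–C9, the C8 carbinol and C17; its ring oxygen becomes the 9-acetate oxygen. Acrolein and acetylene later supply C2–C5, joined by enyne/ring-closing metathesis.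

Key step: step 7

Remark: C1–C20 are the briarane locants of the target and are used for every intermediate; sugar C1–C5 of L-arabinose become C6–C10.

Step 1
Reactants: 1 L-arabinose
Product: 2 5-O-(tert-butyldiphenylsilyl)-L-arabinofuranose (anomer mixture)
Conditions: TBDPSCl, pyridine, DMF, rt
Reagents that add atoms: tert-butyl(chloro)diphenylsilane CC(C)(C)[Si](Cl)(c1ccccc1)c1ccccc1
Why: O-Silylation of the only primary hydroxyl, which exists only in the furanose tautomer, should drain the ring equilibrium into the 5-O-silyl furanose without touching a stereocentre.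

Step 2
Reactants: 2 5-O-silyl arabinofuranose
Product: 3 5-O-(tert-butyldiphenylsilyl)-1,2-O-isopropylidene-β-L-arabinofuranose
Conditions: 2,2-dimethoxypropane, TsOH·H2O (cat.), acetone, rt
Reagents that add atoms: 2,2-dimethoxypropane COC(C)(C)OC
Why: Acid-catalysed transacetalisation closes the cis-fused 1,2-dioxolane (the 3-OH is trans and cannot take part), which fixes the β-L-furanose and leaves only the C8 hydroxyl free.

Step 3
Reactants: 3 acetonide
Product: 4 5-O-(tert-butyldiphenylsilyl)-1,2-O-isopropylidene-β-L-threo-pentofuranos-3-ulose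
Conditions: Dess–Martin periodinane, NaHCO3, CH2Cl2, rt
Reagents that add atoms: none
Why: Dess–Martin oxidation of the lone secondary alcohol gives the C8 ketone under buffered, non-basic conditions that should not epimerise C7 or C9.

Step 4
Reactants: 4 ulose; 5 N,N-dimethylpropanamide
Product: 6 3-C-[(2R)-1-(dimethylamino)-1-oxopropan-2-yl]-5-O-(tert-butyldiphenylsilyl)-1,2-O-isopropylidene-β-L-lyxofuranose
Conditions: LiN(iPr)2, 5, THF, −78 °C; then 4, −78 °C; NH4Cl
Reagents that add atoms: N,N-dimethylpropanamide (5) CCC(=O)N(C)C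
Why: Aldol addition of the (Z)-lithium amide enolate on the convex face of the bicycle (anti to the dioxolane and to C10) sets C8, and a Zimmerman–Traxler chair in which lithium also binds O7 (C7 axial, C9 equatorial) should place the C17 methyl syn to the new hydroxyl along C19–C17–C8–C9 (17R).

Step 5
Reactants: 6 aldol adduct
Product: 7 3-C-[(2R)-1-(dimethylamino)-1-oxopropan-2-yl]-1,2-O-isopropylidene-β-L-lyxofuranose
Conditions: Bu4NF, AcOH, THF, 0 °C → rt
Reagents that add atoms: none
Why: Fluoride cleaves the primary silyl ether by Si–F bond formation, and the acetic acid buffer should suppress retro-aldol cleavage of the tertiary β-hydroxy amide.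

Step 6
Reactants: 7 diol; 8 2-(triphenyl-λ5-phosphanylidene)propanal
Product: 10 (E)-2-methyl enal (C12 aldehyde, C11 methyl, C10=C11) bonded through C10 to C9 of the furanose, via aldehyde 9 (not isolated)
Conditions: Dess–Martin periodinane, CH2Cl2, 0 °C; then 8, 40 °C
Reagents that add atoms: 2-(triphenyl-λ5-phosphanylidene)propanal (8) CC(C=O)=P(c1ccccc1)(c1ccccc1)c1ccccc1
Why: Oxidation of the primary alcohol (the tertiary one is inert) and Wittig olefination with the stabilised α-methyl ylide in the same flask should give the (E)-enal, the α-alkoxy aldehyde being trapped before it can epimerise.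

Step 7
Reactants: 10 enal; 11 3-methylpentane-2,4-dione
Product: 14 4,6-dimethyl-5-(furanos-4-yl)cyclohex-2-en-1-one (C14 ketone, C12=C13, methyl-bearing C11 and C1 as epimer mixtures, C10 configured as in the target), via Michael adduct 12 (not isolated), via keto aldehyde 13 (not isolated)
Conditions: K2CO3 (0.5 equiv), MeOH, 0 → 40 °C
Reagents that add atoms: 3-methylpentane-2,4-dione (11) CC(=O)C(C)C(C)=O
Why: Carbonate deprotonates the diketone, whose carbanion adds in a Michael reaction to C10 of the enal (C1–C10 bond); methoxide then removes one acetyl group of the now non-enolisable 1,3-diketone by retro-Claisen cleavage, which makes the addition irreversible, and the freed methyl ketone condenses through C13 with the C12 aldehyde (C12–C13 bond) and dehydrates to the enone. The closest known reaction type is the Robinson-type Michael/aldol [3+3] annulation of 1,3-dicarbonyl compounds with enals, combined with the deacylation of 2,2-disubstituted 1,3-diketones. The ring closes by a 6-(enolendo)-exo-trig aldol addition, the only closure open to the 1,5-keto aldehyde because the alternatives would give four-membered rings. C10 is the only lasting new stereocentre: allylic 1,3-strain with the C11 methyl holds H9 in the enal plane, so the nucleophile should enter anti to the quaternary C8 on the side of the ring oxygen, which gives the 9,10-syn adduct; C1 and C11 form as inconsequential epimer mixtures that are reset in steps 8 and 10. The step needs deacylation at the exocyclic acetyl group only and no elimination at the sugar, which the higher electrophilicity of the unconjugated methyl ketone and the mild carbonate/methanol medium should secure.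

Step 8
Reactants: 14 enone; 15 acrolein
Product: 16 C1-quaternary aldol (1S-methyl, (2S)-1-hydroxyprop-2-enyl group at C1; C11 epimer mixture)
Conditions: LiN(iPr)2 (2.2 equiv), THF, −78 °C; acrolein, −78 °C; AcOH
Reagents that add atoms: acrolein (15) C=CC=O
Why: After the first equivalent of base has taken the tertiary hydroxyl, kinetic deprotonation gives the cross-conjugated α'-enolate, which should add 1,2 to acrolein anti to the C10 substituent (C2 trans to C9) through a Zimmerman–Traxler chair that places the C1 methyl syn to the new hydroxyl (2S).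

Step 9
Reactants: 16 aldol
Product: 17 2-O-(tert-butyldimethylsilyl) ether of 16
Conditions: TBSOTf (1.1 equiv), 2,6-lutidine, CH2Cl2, −78 °C
Reagents that add atoms: tert-butyldimethylsilyl trifluoromethanesulfonate CC(C)(C)[Si](C)(C)OS(=O)(=O)C(F)(F)F
Why: Silylation of the secondary allylic alcohol should outpace that of the hindered tertiary C8 hydroxyl and blocks retro-aldol cleavage at the quaternary C1 in the later basic steps.

Step 10
Reactants: 17 silyl ether
Product: 19 γ-hydroxy enone (11-OH trans to C9, C12=C13, C14 ketone), via silyl dienol ether 18 (not isolated)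
Conditions: TMSOTf, Et3N, CH2Cl2, 0 °C; then mCPBA, NaHCO3, −20 °C; 1 M HCl, THF, 0 °C
Reagents that add atoms: 3-chloroperoxybenzoic acid O=C(OO)c1cccc(Cl)c1
Why: Soft enolisation can only go toward C11 because C1 is quaternary, and vinylogous Rubottom oxidation of the 2-silyloxy diene at its terminus C11, anti to the C10 substituent and the axial C1 methyl, should give the 11-hydroxy enone (the transient C8 silyl ether falls off in the acidic work-up).

Step 11
Reactants: 19 γ-hydroxy enone
Product: 20 12,13-epoxy ketone (epoxide cis to 11-OH)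
Conditions: tBuOOH, DBU, CH2Cl2, 0 °C
Reagents that add atoms: tert-butyl hydroperoxide CC(C)(C)OO
Why: Weitz–Scheffer epoxidation by the hydroperoxide anion is expected on the face of the neighbouring tertiary hydroxyl (hydrogen-bonded delivery, opposite the C11 and C1 methyl groups), which sets the C12–O bond.

Step 12
Reactants: 20 epoxy ketone
Product: 21 allylic diol (C13=C14, 12-OH cis to 11-OH)
Conditions: N2H4·H2O, AcOH (cat.), MeOH, 0 °C → rt, argon
Reagents that add atoms: none
Why: Wharton transposition: the epoxy hydrazone fragments with loss of nitrogen, moving the double bond to C13=C14 and freeing the C12 hydroxyl with the configuration of the epoxide C12–O bond.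

Step 13
Reactants: 21 allylic diol
Product: 22 12-butanoate
Conditions: (PrCO)2O, Et3N, DMAP (cat.), CH2Cl2, 0 °C → rt
Reagents that add atoms: butanoic anhydride CCCC(=O)OC(=O)CCC
Why: DMAP-catalysed acylation should take the only secondary hydroxyl and leave the tertiary ones at C8 and C11 free.

Step 14
Reactants: 22 butanoate
Product: 23 lactol (furanose with free anomeric 6-OH and 7-OH)
Conditions: AcOH/H2O (4:1), 50 °C
Reagents that add atoms: water O
Why: Acid hydrolysis of the anomeric dioxolane frees the masked C6 aldehyde and O7, while the amide cannot lactonise onto the trans-disposed O7 of the closed furanose and the silyl ether and ester should survive.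

Step 15
Reactants: 23 lactol; 24 ethynylmagnesium bromide
Product: 25 (6R)-alkynyl tetraol (open chain C6–C9 with 6-, 7-, 8-, 9-OH; C5≡C4H)
Conditions: HC≡CMgBr (excess), THF, −20 → 0 °C; NH4Cl
Reagents that add atoms: ethynylmagnesium bromide (24) C#C[Mg]Br
Why: The acetylide should add to the open hydroxy aldehyde under chelation control (magnesium bridging the C6 carbonyl and the O7 alkoxide, attack anti to C8) to give the 6,7-syn diol, and acetylide Grignard reagents are too weakly nucleophilic to attack the hindered butanoate or the amide at this temperature.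

Step 16
Reactants: 25 tetraol
Product: 26 6,7-O-isopropylidene derivative
Conditions: 2-methoxypropene (1.5 equiv), PPTS (cat.), CH2Cl2, −20 °C
Reagents that add atoms: 2-methoxypropene C=C(C)OC
Why: Kinetic acetalisation should pick the unhindered secondary–secondary 6,7-diol over the pairs that involve the congested tertiary C8 hydroxyl, which leaves O9 as the only free secondary hydroxyl.

Step 17
Reactants: 26 acetonide
Product: 27 9-acetate
Conditions: Ac2O, pyridine, DMAP (cat.), 0 °C → rt
Reagents that add atoms: acetic anhydride CC(=O)OC(C)=O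
Why: Acetylation of the one remaining secondary hydroxyl fixes the acetate on O9 before O7 is released, so that the later lactonisation has only one five-membered option.

Step 18
Reactants: 27 enyne
Product: 29 ten-membered (3Z)-3,5(16)-diene (6,7-acetonide, C19 amide), via triene 28 (not isolated)
Conditions: second-generation Grubbs catalyst RuCl2(=CHPh)(PCy3)(H2IMes) (15 mol %), ethylene (1 atm), toluene, 60 °C; then argon, high dilution, 80 °C
Reagents that add atoms: ethylene C=C
Why: Enyne cross-metathesis of the terminal alkyne with ethylene gives the 2-substituted butadiene, whose vinyl end should then close the ten-membered ring by ring-closing metathesis with the C2 vinyl group, the Z alkene being the less strained one in this trans-fused ring.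

Step 19
Reactants: 29 macrocycle
Product: 30 6-hydroxy γ-lactone (O7–C19)
Conditions: AcOH/THF/H2O (3:1:1), 55 °C
Reagents that add atoms: water O
Why: Acid removes the 6,7-acetonide and the freed O7 hydroxyl should displace dimethylamine from the γ-disposed amide (hydroxyl-assisted lactonisation, five-membered ring preferred over the six-membered one through O6), O9 being blocked as the acetate.

Step 20
Reactants: 30 allylic alcohol
Product: 31 (6S)-chloride
Conditions: PPh3, hexachloroacetone, CH2Cl2, −30 → 0 °C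
Reagents that add atoms: hexachloroacetone ClC(Cl)(Cl)C(=O)C(Cl)(Cl)Cl
Why: The only secondary alcohol is converted through its alkoxyphosphonium ion into the chloride by SN2 displacement with inversion (6R to 6S), conditions under which allylic alcohols are expected to react without allylic transposition.

Step 21
Reactants: 31 chloride
Product: 32 13,14-epoxide (2-O-silyl ether of the target)
Conditions: VO(acac)2 (10 mol %), tBuOOH, CH2Cl2, 0 °C → rt
Reagents that add atoms: tert-butyl hydroperoxide CC(C)(C)OO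
Why: Vanadium-catalysed epoxidation should be delivered by the homoallylic tertiary 11-OH to its own face of C13=C14 (also the face opposite the axial C1 methyl), while the diene has no allylic or homoallylic free hydroxyl and is deactivated by the allylic chloride.

Step 22
Reactants: 32 silyl ether
Product: 33 CNP0325729.2 (target)
Conditions: HF·pyridine, pyridine, THF, 0 °C → rt
Reagents that add atoms: none
Why: Buffered hydrogen fluoride cleaves the silyl ether by Si–F bond formation under conditions that should spare the epoxide, the esters and the allylic chloride.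

**Compound list**

1 | L-arabinose (aldehydo form drawn) | O=C[C@H](O)[C@@H](O)[C@@H](O)CO | starting material
2 | 5-O-(tert-butyldiphenylsilyl)-L-arabinofuranose | CC(C)(C)[Si](c1ccccc1)(c1ccccc1)OC[C@@H]1OC(O)[C@H](O)[C@H]1O | intermediate
3 | 5-O-(tert-butyldiphenylsilyl)-1,2-O-isopropylidene-β-L-arabinofuranose | CC(C)(C)[Si](c1ccccc1)(c1ccccc1)OC[C@@H]1O[C@@H]2OC(C)(C)O[C@@H]2[C@H]1O | intermediate
4 | 5-O-(tert-butyldiphenylsilyl)-1,2-O-isopropylidene-β-L-threo-pentofuranos-3-ulose | CC(C)(C)[Si](c1ccccc1)(c1ccccc1)OC[C@@H]1O[C@@H]2OC(C)(C)O[C@@H]2C1=O | intermediate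
5 | N,N-dimethylpropanamide | CCC(=O)N(C)C | starting material
6 | 3-C-[(2R)-1-(dimethylamino)-1-oxopropan-2-yl]-5-O-(tert-butyldiphenylsilyl)-1,2-O-isopropylidene-β-L-lyxofuranose | CC(C)(C)[Si](c1ccccc1)(c1ccccc1)OC[C@@H]1O[C@@H]2OC(C)(C)O[C@@H]2[C@@]1(O)[C@@H](C)C(=O)N(C)C | intermediate
7 | 3-C-[(2R)-1-(dimethylamino)-1-oxopropan-2-yl]-1,2-O-isopropylidene-β-L-lyxofuranose | OC[C@@H]1O[C@@H]2OC(C)(C)O[C@@H]2[C@@]1(O)[C@@H](C)C(=O)N(C)C | intermediate
8 | 2-(triphenyl-λ5-phosphanylidene)propanal | CC(C=O)=P(c1ccccc1)(c1ccccc1)c1ccccc1 | starting material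
9 | C10 aldehyde of 7 (pentodialdo-1,4-furanose) | O=C[C@@H]1O[C@@H]2OC(C)(C)O[C@@H]2[C@@]1(O)[C@@H](C)C(=O)N(C)C | intermediate
10 | (E)-2-methyl enal on the furanose (C9–C12; 6,7-O-isopropylidene; 8-OH; C17 amide branch) | O=C/C(C)=C/[C@@H]1O[C@@H]2OC(C)(C)O[C@@H]2[C@@]1(O)[C@@H](C)C(=O)N(C)C | intermediate
11 | 3-methylpentane-2,4-dione | CC(=O)C(C)C(C)=O | starting material
12 | Michael adduct (C1 bearing methyl and two acetyl groups, bonded to C10; C11 epimers) | O=CC(C)[C@@H](C(C)(C(C)=O)C(C)=O)[C@@H]1O[C@@H]2OC(C)(C)O[C@@H]2[C@@]1(O)[C@@H](C)C(=O)N(C)C | intermediate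
13 | 1,5-keto aldehyde (C14 methyl ketone, C12 aldehyde; C1 and C11 epimers) | O=CC(C)[C@@H](C(C)C(C)=O)[C@@H]1O[C@@H]2OC(C)(C)O[C@@H]2[C@@]1(O)[C@@H](C)C(=O)N(C)C | intermediate
14 | 4,6-dimethyl-5-(furanos-4-yl)cyclohex-2-en-1-one (C1 and C11 epimers) | CC1C(=O)C=CC(C)[C@@H]1[C@@H]1O[C@@H]2OC(C)(C)O[C@@H]2[C@@]1(O)[C@@H](C)C(=O)N(C)C | intermediate
15 | acrolein | C=CC=O | starting material
16 | C1-quaternary aldol (1S, 2S; C11 epimers) | C=C[C@H](O)[C@@]1(C)C(=O)C=CC(C)[C@@H]1[C@@H]1O[C@@H]2OC(C)(C)O[C@@H]2[C@@]1(O)[C@@H](C)C(=O)N(C)C | intermediate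
17 | 2-O-(tert-butyldimethylsilyl) ether of 16 | C=C[C@H](O[Si](C)(C)C(C)(C)C)[C@@]1(C)C(=O)C=CC(C)[C@@H]1[C@@H]1O[C@@H]2OC(C)(C)O[C@@H]2[C@@]1(O)[C@@H](C)C(=O)N(C)C | intermediate
18 | trimethylsilyl dienol ether (C14–OSiMe3, C13=C14, C11=C12; C8–OSiMe3) | C=C[C@H](O[Si](C)(C)C(C)(C)C)[C@@]1(C)C(O[Si](C)(C)C)=CC=C(C)[C@@H]1[C@@H]1O[C@@H]2OC(C)(C)O[C@@H]2[C@@]1(O[Si](C)(C)C)[C@@H](C)C(=O)N(C)C | intermediate
19 | γ-hydroxy enone (11-OH) | C=C[C@H](O[Si](C)(C)C(C)(C)C)[C@@]1(C)C(=O)C=C[C@@](C)(O)[C@@H]1[C@@H]1O[C@@H]2OC(C)(C)O[C@@H]2[C@@]1(O)[C@@H](C)C(=O)N(C)C | intermediate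
20 | 12,13-epoxy ketone | C=C[C@H](O[Si](C)(C)C(C)(C)C)[C@@]1(C)C(=O)[C@H]2O[C@H]2[C@@](C)(O)[C@@H]1[C@@H]1O[C@@H]2OC(C)(C)O[C@@H]2[C@@]1(O)[C@@H](C)C(=O)N(C)C | intermediate
21 | 11,12-diol with C13=C14 | C=C[C@H](O[Si](C)(C)C(C)(C)C)[C@@]1(C)C=C[C@@H](O)[C@@](C)(O)[C@@H]1[C@@H]1O[C@@H]2OC(C)(C)O[C@@H]2[C@@]1(O)[C@@H](C)C(=O)N(C)C | intermediate
22 | 12-butanoate | C=C[C@H](O[Si](C)(C)C(C)(C)C)[C@@]1(C)C=C[C@@H](OC(=O)CCC)[C@@](C)(O)[C@@H]1[C@@H]1O[C@@H]2OC(C)(C)O[C@@H]2[C@@]1(O)[C@@H](C)C(=O)N(C)C | intermediate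
23 | lactol (6-OH anomers, 7-OH free) | C=C[C@H](O[Si](C)(C)C(C)(C)C)[C@@]1(C)C=C[C@@H](OC(=O)CCC)[C@@](C)(O)[C@@H]1[C@@H]1OC(O)[C@H](O)[C@@]1(O)[C@@H](C)C(=O)N(C)C | intermediate
24 | ethynylmagnesium bromide | C#C[Mg]Br | starting material
25 | (6R)-alkynyl tetraol | C=C[C@H](O[Si](C)(C)C(C)(C)C)[C@@]1(C)C=C[C@@H](OC(=O)CCC)[C@@](C)(O)[C@@H]1[C@H](O)[C@](O)([C@@H](C)C(=O)N(C)C)[C@@H](O)[C@H](O)C#C | intermediate
26 | 6,7-O-isopropylidene derivative of 25 | C=C[C@H](O[Si](C)(C)C(C)(C)C)[C@@]1(C)C=C[C@@H](OC(=O)CCC)[C@@](C)(O)[C@@H]1[C@H](O)[C@](O)([C@@H](C)C(=O)N(C)C)[C@H]1OC(C)(C)O[C@@H]1C#C | intermediate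
27 | 9-acetate of 26 | C=C[C@H](O[Si](C)(C)C(C)(C)C)[C@@]1(C)C=C[C@@H](OC(=O)CCC)[C@@](C)(O)[C@@H]1[C@H](OC(C)=O)[C@](O)([C@@H](C)C(=O)N(C)C)[C@H]1OC(C)(C)O[C@@H]1C#C | intermediate
28 | triene (buta-1,3-dien-2-yl group at C6) | C=C[C@H](O[Si](C)(C)C(C)(C)C)[C@@]1(C)C=C[C@@H](OC(=O)CCC)[C@@](C)(O)[C@@H]1[C@H](OC(C)=O)[C@](O)([C@@H](C)C(=O)N(C)C)[C@H]1OC(C)(C)O[C@@H]1C(=C)C=C | intermediate
29 | ten-membered (3Z)-3,5(16)-diene, 6,7-acetonide, C19 amide | C=C1/C=C\[C@H](O[Si](C)(C)C(C)(C)C)[C@@]2(C)C=C[C@@H](OC(=O)CCC)[C@@](C)(O)[C@@H]2[C@H](OC(C)=O)[C@](O)([C@@H](C)C(=O)N(C)C)[C@H]2OC(C)(C)O[C@@H]21 | intermediate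
30 | (6R)-6-hydroxy γ-lactone | C=C1/C=C\[C@H](O[Si](C)(C)C(C)(C)C)[C@@]2(C)C=C[C@@H](OC(=O)CCC)[C@@](C)(O)[C@@H]2[C@H](OC(C)=O)[C@]2(O)[C@@H](C)C(=O)O[C@H]2[C@@H]1O | intermediate
31 | (6S)-6-chloride | C=C1/C=C\[C@H](O[Si](C)(C)C(C)(C)C)[C@@]2(C)C=C[C@@H](OC(=O)CCC)[C@@](C)(O)[C@@H]2[C@H](OC(C)=O)[C@]2(O)[C@@H](C)C(=O)O[C@H]2[C@H]1Cl | intermediate
32 | 2-O-(tert-butyldimethylsilyl) ether of the target | C=C1/C=C\[C@H](O[Si](C)(C)C(C)(C)C)[C@@]2(C)[C@H]3O[C@H]3[C@@H](OC(=O)CCC)[C@@](C)(O)[C@@H]2[C@H](OC(C)=O)[C@]2(O)[C@@H](C)C(=O)O[C@H]2[C@H]1Cl | intermediate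
33 | CNP0325729.2 | C=C1/C=C\[C@H](O)[C@@]2(C)[C@H]3O[C@H]3[C@@H](OC(=O)CCC)[C@@](C)(O)[C@@H]2[C@H](OC(C)=O)[C@]2(O)[C@@H](C)C(=O)O[C@H]2[C@H]1Cl | target

**Step count and risks**

Total step count: 22. Longest linear sequence: 22 steps, from L-arabinose (1).

Steps most likely to fail:

1. Step 18 (macrocyclisation). The hindered C2 vinyl group may not engage, so that oligomerisation, exo-mode enyne closure or formation of the E alkene competes. Fallback, from 27 back to 29: α-selective hydrostannation of the alkyne (Bu3SnH, Mo(CO)3(CNtBu)3 cat., THF) should give the 2-stannyl alkene F2; iododestannylation (I2, CH2Cl2, 0 °C) gives the 2-iodoalkene F3; an intramolecular Heck reaction onto the C2 vinyl group (Pd(OAc)2, P(o-tol)3, Ag2CO3, MeCN, high dilution) closes the C4–C5 bond to give 29, the ring being relied on to favour the Z alkene.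

2. Step 7 (key step). Michael addition at the congested C1–C10 bond may be slow or reversible, facial selectivity at C10 may be poor, or the enal may degrade in base before deacylation locks the adduct. Fallback, from 10 back to 14: annulation with allyl 2-methyl-3-oxobutanoate (DBU cat., MeCN; then pyrrolidine, AcOH, 40 °C) gives the stable allyl β-keto ester F1, still forming both ring bonds in one operation; deallylation–decarboxylation under neutral conditions (Pd(PPh3)4 cat., morpholine, THF) then gives 14.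

3. Step 12 (Wharton transposition). Hydrazone formation at the ketone between the quaternary C1 and the epoxide may be sluggish, leaving time for epoxide opening or over-reduction. Fallback, from 20 back to 21: 1,2-reduction (NaBH4, CeCl3·7H2O, MeOH, −40 °C) gives the epoxy alcohol F4; 1,1'-thiocarbonyldiimidazole (DMAP, CH2Cl2) gives the imidazolylthiocarbonate F5; radical fragmentation (Bu3SnH, AIBN, benzene, 80 °C) opens the epoxide from the C14 radical to give 21.

Further compounds

F1 | step 7 | allyl 1,3-dimethyl-2-oxo-6-(furanos-4-yl)cyclohex-3-ene-1-carboxylate (C1 allyl ester analogue of 14) | C=CCOC(=O)C1(C)C(=O)C=CC(C)[C@@H]1[C@@H]1O[C@@H]2OC(C)(C)O[C@@H]2[C@@]1(O)[C@@H](C)C(=O)N(C)C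
F2 | step 18 | 5-(tributylstannyl) alkene from 27 | C=C[C@H](O[Si](C)(C)C(C)(C)C)[C@@]1(C)C=C[C@@H](OC(=O)CCC)[C@@](C)(O)[C@@H]1[C@H](OC(C)=O)[C@](O)([C@@H](C)C(=O)N(C)C)[C@H]1OC(C)(C)O[C@@H]1C(=C)[Sn](CCCC)(CCCC)CCCC
F3 | step 18 | 5-iodo alkene from F2 | C=C[C@H](O[Si](C)(C)C(C)(C)C)[C@@]1(C)C=C[C@@H](OC(=O)CCC)[C@@](C)(O)[C@@H]1[C@H](OC(C)=O)[C@](O)([C@@H](C)C(=O)N(C)C)[C@H]1OC(C)(C)O[C@@H]1C(I)=C
F4 | step 12 | 12,13-epoxy-14-ol from 20 (either C14 epimer) | C=C[C@H](O[Si](C)(C)C(C)(C)C)[C@@]1(C)C(O)[C@H]2O[C@H]2[C@@](C)(O)[C@@H]1[C@@H]1O[C@@H]2OC(C)(C)O[C@@H]2[C@@]1(O)[C@@H](C)C(=O)N(C)C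
F5 | step 12 | 14-O-(imidazol-1-ylthiocarbonyl) derivative of F4 | C=C[C@H](O[Si](C)(C)C(C)(C)C)[C@@]1(C)C(OC(=S)n2ccnc2)[C@H]2O[C@H]2[C@@](C)(O)[C@@H]1[C@@H]1O[C@@H]2OC(C)(C)O[C@@H]2[C@@]1(O)[C@@H](C)C(=O)N(C)C
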